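**Retrosynthetic overview**

- Ring numbering: C1 (methyl-bearing alkene carbon), C2 (=CH), C3 (bears ring Ar1, the chalcone-carrying resorcinol), C4 (bears the aroyl of ring Ar2), C5 (bears ring Ar3), C6 (CH2). The route rests on the C4 aroyl group being an ortho-hydroxyaryl ketone (ring Ar2) that can chelate a chiral Lewis acid, and on C4–C5–C6–C1 being closable first as a cyclobutane that carries C2=C3 as a styryl arm on C1.
- Disconnections, latest first: the ring Ar1 enone C=C (Claisen–Schmidt); the ring Ar2 side chain (Suzuki–Miyaura at a bromine placeholder); C3–C4 (1,3-shift of a vinylcyclobutane, breaking C1–C4); C5–C6 and C4–C1 ([2+2] photocycloaddition of a 2'-hydroxychalcone with an aryl diene).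
- The chalcone comes from 2-bromoresorcinol and 2,4-dihydroxybenzaldehyde. The diene comes from 2,4-dihydroxyacetophenone by 3-iodination and Suzuki coupling with a dienylboronate; the ring Ar1 acetyl group is carried unmasked, which removes a ketalisation and a hydrolysis.
- Ring order: cyclobutane (step 9), then cyclohexene by ring expansion (step 10); all arenes are bought.

Key step: step 9

Assumption: tBu-pybox is used as the enantiomer that delivers the (5S) centre; the sense of induction is to be checked on the first run.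

**Route**

Step 1
Reactants: 1 2-bromoresorcinol
Product: 2 1-(3-bromo-2,4-dihydroxyphenyl)ethanone
Conditions: AcOH, BF3·OEt2, 90 °C; aq. NaOAc work-up
Reagents that add atoms: acetic acid CC(=O)O
Why: Friedel–Crafts (Nencki-type) C-acylation should occur at C4, the only position ortho to one hydroxyl and para to the other, which places bromine between the two oxygens.

Step 2
Reactants: 2 1-(3-bromo-2,4-dihydroxyphenyl)ethanone
Product: 3 1-[3-bromo-2-hydroxy-4-(methoxymethoxy)phenyl]ethanone
Conditions: MOMCl (1.1 equiv), iPr2NEt, CH2Cl2, 0 °C → rt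
Reagents that add atoms: chloromethyl methyl ether COCCl
Why: Williamson-type O-alkylation should be selective for the 4-OH because the 2-OH is hydrogen-bonded to the ketone and is left free for later chelation.

Step 3
Reactants: 4 2,4-dihydroxybenzaldehyde
Product: 5 2,4-bis(methoxymethoxy)benzaldehyde
Conditions: MOMCl (3 equiv), K2CO3, acetone, reflux
Reagents that add atoms: chloromethyl methyl ether COCCl
Why: Exhaustive O-alkylation of both phenoxides under forcing carbonate conditions gives the base-stable aldehyde partner used in steps 4 and 13.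

Step 4
Reactants: 3 1-[3-bromo-2-hydroxy-4-(methoxymethoxy)phenyl]ethanone; 5 2,4-bis(methoxymethoxy)benzaldehyde
Product: 7 (E)-1-[3-bromo-2-hydroxy-4-(methoxymethoxy)phenyl]-3-[2,4-bis(methoxymethoxy)phenyl]prop-2-en-1-one, via β-hydroxy ketone 6 (not isolated)
Conditions: KOH, EtOH/H2O, rt; AcOH to pH 6
Reagents that add atoms: none
Why: Claisen–Schmidt condensation of the methyl ketone enolate with the non-enolisable aldehyde, followed by E1cB dehydration, should give the E 2'-hydroxychalcone, and MOM ethers and the aryl bromide are inert to hydroxide at room temperature.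

Step 5
Reactants: 8 2,4-dihydroxyacetophenone
Product: 9 1-(2,4-dihydroxy-3-iodophenyl)ethanone
Conditions: I2, HIO3, EtOH/H2O, rt
Reagents that add atoms: iodine II; iodic acid OI(=O)=O
Why: Electrophilic iodination with iodine and iodic acid is known to go to the doubly activated 3-position between the two hydroxyls of resacetophenone.

Step 6
Reactants: 9 1-(2,4-dihydroxy-3-iodophenyl)ethanone
Product: 10 1-[3-iodo-2,4-bis(methoxymethoxy)phenyl]ethanone
Conditions: NaH (2.05 equiv), DMF, 0 °C; MOMCl, 0 °C → rt
Reagents that add atoms: chloromethyl methyl ether COCCl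
Why: Both phenols, including the hindered chelated one, are alkylated as their sodium phenoxides, and the base is limited to two equivalents so that the methyl ketone is not enolised.

Step 7
Reactants: 11 2-methylbut-1-en-3-yne; 12 pinacolborane
Product: 13 (E)-4,4,5,5-tetramethyl-2-(3-methylbuta-1,3-dien-1-yl)-1,3,2-dioxaborolane
Conditions: Cp2Zr(H)Cl (5 mol%), Et3N (10 mol%), neat, 60 °C
Reagents that add atoms: none
Why: Zirconium-catalysed syn hydroboration of the terminal alkyne places boron at the terminus and gives the E dienylboronate, the 1,1-disubstituted alkene being untouched.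

Step 8
Reactants: 10 1-[3-iodo-2,4-bis(methoxymethoxy)phenyl]ethanone; 13 (E)-4,4,5,5-tetramethyl-2-(3-methylbuta-1,3-dien-1-yl)-1,3,2-dioxaborolane
Product: 14 1-[3-[(1E)-3-methylbuta-1,3-dien-1-yl]-2,4-bis(methoxymethoxy)phenyl]ethanone
Conditions: Pd(OAc)2 (5 mol%), SPhos (10 mol%), K3PO4, THF/H2O, 60 °C
Reagents that add atoms: none
Why: Suzuki–Miyaura coupling with a ligand suited to di-ortho-substituted aryl halides should transfer the dienyl group with retention of E geometry, and the ketone is tolerated.

Step 9
Reactants: 7 (E)-1-[3-bromo-2-hydroxy-4-(methoxymethoxy)phenyl]-3-[2,4-bis(methoxymethoxy)phenyl]prop-2-en-1-one; 14 1-[3-[(1E)-3-methylbuta-1,3-dien-1-yl]-2,4-bis(methoxymethoxy)phenyl]ethanone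
Product: 15 [(1R,2S,4S)-2-[(E)-2-[3-acetyl-2,6-bis(methoxymethoxy)phenyl]ethenyl]-4-[2,4-bis(methoxymethoxy)phenyl]-2-methylcyclobutyl][3-bromo-2-hydroxy-4-(methoxymethoxy)phenyl]methanone
Conditions: Ru(bpy)3(PF6)2 (2.5 mol%), Sc(OTf)3 (10 mol%), tBu-pybox (15 mol%, enantiomer chosen for the configuration of 15), diene used in threefold excess and the surplus recovered unchanged, iPrOAc/MeCN 3:1, degassed, blue LEDs (450 nm), 0 °C
Reagents that add atoms: none
Why: Under blue light Ru(bpy)3(PF6)2 should pass triplet energy only to the chalcone that is chelated through its ortho-hydroxy ketone to the Sc(OTf)3–pybox complex, because only the bound enone has a triplet low enough to be reached, while free 7 and the aryl diene 14 are too high in triplet energy to be sensitised. The enone triplet bonds from C5 to the CH2 terminus C6 of the diene and gives a 1,4-diradical that is acyl-stabilised at C4 and tertiary allylic at C1. After intersystem crossing the diradical closes C4–C1 in the four-membered mode, since the allyl radical is born E from the s-trans diene and cannot reach C3. The closest known reaction type is the enantioselective, Lewis-acid-catalysed, triplet-sensitised [2+2] photocycloaddition of 2'-hydroxychalcones with 1,3-dienes and styrenes. C5 is set by the pybox ligand, which shields one face of the bound enone β-carbon; C4 ends trans to C5 because the diradical closes to the less crowded trans-1,2 arrangement; the quaternary C1 should carry the styryl arm trans to the aroyl group, and this centre is erased in step 10. The step needs attack at the terminal 1,1-disubstituted alkene and not at the styrenic C2=C3 bond, which the unhindered CH2 and the more stabilised radical it leaves should secure, and it needs the chalcone to win scandium against the MOM ethers and the acetyl group, which its bidentate phenol–ketone binding should secure.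

Step 10
Reactants: 15 [(1R,2S,4S)-2-[(E)-2-[3-acetyl-2,6-bis(methoxymethoxy)phenyl]ethenyl]-4-[2,4-bis(methoxymethoxy)phenyl]-2-methylcyclobutyl][3-bromo-2-hydroxy-4-(methoxymethoxy)phenyl]methanone
Product: 16 [(1R,2S,6S)-2-[3-acetyl-2,6-bis(methoxymethoxy)phenyl]-6-[2,4-bis(methoxymethoxy)phenyl]-4-methylcyclohex-3-en-1-yl][3-bromo-2-hydroxy-4-(methoxymethoxy)phenyl]methanone
Conditions: Sc(OTf)3 (20 mol%), 4 Å MS, CH2Cl2, −20 °C → rt
Reagents that add atoms: none
Why: Vinylcyclobutane-to-cyclohexene 1,3-shift of a donor–acceptor cyclobutane: scandium chelation of the ortho-hydroxyaryl ketone should ionise the strained C1–C4 bond into a scandium enolate and an allyl cation stabilised by the 2,6-dioxygenated styryl arm, and reclosure of the cisoid ion pair from C4 to C3 with the enolate oxygen still held over C1 (aroyl endo, E-aryl outside) should set C3 and C4 cis while C4 settles trans to the untouched C5 centre; this relative configuration is predicted and not yet proven.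

Step 11
Reactants: 17 3-methylbut-1-yne; 12 pinacolborane
Product: 18 (E)-4,4,5,5-tetramethyl-2-(3-methylbut-1-en-1-yl)-1,3,2-dioxaborolane
Conditions: Cp2Zr(H)Cl (5 mol%), Et3N (10 mol%), neat, 60 °C
Reagents that add atoms: none
Why: The same zirconium-catalysed syn hydroboration of a terminal alkyne gives the E alkenylboronate needed for the ring Ar2 side chain.

Step 12
Reactants: 16 [(1R,2S,6S)-2-[3-acetyl-2,6-bis(methoxymethoxy)phenyl]-6-[2,4-bis(methoxymethoxy)phenyl]-4-methylcyclohex-3-en-1-yl][3-bromo-2-hydroxy-4-(methoxymethoxy)phenyl]methanone; 18 (E)-4,4,5,5-tetramethyl-2-(3-methylbut-1-en-1-yl)-1,3,2-dioxaborolane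
Product: 19 [(1R,2S,6S)-2-[3-acetyl-2,6-bis(methoxymethoxy)phenyl]-6-[2,4-bis(methoxymethoxy)phenyl]-4-methylcyclohex-3-en-1-yl][2-hydroxy-4-(methoxymethoxy)-3-[(E)-3-methylbut-1-en-1-yl]phenyl]methanone
Conditions: Pd(OAc)2 (5 mol%), SPhos (10 mol%), K3PO4, 1,4-dioxane/H2O, 80 °C
Reagents that add atoms: none
Why: Suzuki–Miyaura coupling at the di-ortho-oxygenated aryl bromide should install the E side chain with retention of alkene geometry, and the chelated phenol is left free so that its phenoxide shields the C4 ketone from enolisation here and in step 13.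

Step 13
Reactants: 19 [(1R,2S,6S)-2-[3-acetyl-2,6-bis(methoxymethoxy)phenyl]-6-[2,4-bis(methoxymethoxy)phenyl]-4-methylcyclohex-3-en-1-yl][2-hydroxy-4-(methoxymethoxy)-3-[(E)-3-methylbut-1-en-1-yl]phenyl]methanone; 5 2,4-bis(methoxymethoxy)benzaldehyde
Product: 21 artonin C heptakis(methoxymethyl) ether (all phenols protected except the chelated 2-OH of ring Ar2), via β-hydroxy ketone 20 (not isolated)
Conditions: KOH, EtOH/H2O, rt, dark; AcOH to pH 6
Reagents that add atoms: none
Why: Claisen–Schmidt condensation: only the ring Ar1 methyl ketone gives a reactive enolate, the ring Ar2 ketone being deactivated as a phenoxide-conjugated (vinylogous carboxylate) carbonyl so that C4 should not epimerise, and E1cB dehydration gives the E enone.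

Step 14
Reactants: 21 artonin C heptakis(methoxymethyl) ether
Product: 22 artonin C, (E)-1-[3-[(1S,5S,6R)-6-[2,4-dihydroxy-3-[(E)-3-methylbut-1-enyl]benzoyl]-5-(2,4-dihydroxyphenyl)-3-methylcyclohex-2-en-1-yl]-2,4-dihydroxyphenyl]-3-(2,4-dihydroxyphenyl)prop-2-en-1-one
Conditions: 3 M aq. HCl, MeOH, 40 °C, dark, argon; buffer to pH 6
Reagents that add atoms: none
Why: Acid-catalysed acetal solvolysis in methanol should remove the seven aryl MOM ethers without touching a stereocentre, and it is kept mild, short and dark to limit hydroxychalcone isomerisation and phenol–alkene cyclisation.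

**Compound list**

1 | 2-bromoresorcinol (2-bromobenzene-1,3-diol) | Oc1cccc(O)c1Br | starting material
2 | 1-(3-bromo-2,4-dihydroxyphenyl)ethanone | CC(=O)c1ccc(O)c(Br)c1O | intermediate
3 | 1-[3-bromo-2-hydroxy-4-(methoxymethoxy)phenyl]ethanone | CC(=O)c1ccc(OCOC)c(Br)c1O | intermediate
4 | 2,4-dihydroxybenzaldehyde | O=Cc1ccc(O)cc1O | starting material
5 | 2,4-bis(methoxymethoxy)benzaldehyde | O=Cc1ccc(OCOC)cc1OCOC | intermediate
6 | 1-[3-bromo-2-hydroxy-4-(methoxymethoxy)phenyl]-3-hydroxy-3-[2,4-bis(methoxymethoxy)phenyl]propan-1-one (racemic carbinol, not isolated) | O=C(CC(O)c1ccc(OCOC)cc1OCOC)c1ccc(OCOC)c(Br)c1O | intermediate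
7 | (E)-1-[3-bromo-2-hydroxy-4-(methoxymethoxy)phenyl]-3-[2,4-bis(methoxymethoxy)phenyl]prop-2-en-1-one | O=C(/C=C/c1ccc(OCOC)cc1OCOC)c1ccc(OCOC)c(Br)c1O | intermediate
8 | 2,4-dihydroxyacetophenone | CC(=O)c1ccc(O)cc1O | starting material
9 | 1-(2,4-dihydroxy-3-iodophenyl)ethanone | CC(=O)c1ccc(O)c(I)c1O | intermediate
10 | 1-[3-iodo-2,4-bis(methoxymethoxy)phenyl]ethanone | CC(=O)c1ccc(OCOC)c(I)c1OCOC | intermediate
11 | 2-methylbut-1-en-3-yne | C=C(C)C#C | starting material
12 | pinacolborane (4,4,5,5-tetramethyl-1,3,2-dioxaborolane) | CC1(C)OBOC1(C)C | starting material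
13 | (E)-4,4,5,5-tetramethyl-2-(3-methylbuta-1,3-dien-1-yl)-1,3,2-dioxaborolane | C=C(C)/C=C/B1OC(C)(C)C(C)(C)O1 | intermediate
14 | 1-[3-[(1E)-3-methylbuta-1,3-dien-1-yl]-2,4-bis(methoxymethoxy)phenyl]ethanone | C=C(C)/C=C/c1c(OCOC)ccc(C(C)=O)c1OCOC | intermediate
15 | [(1R,2S,4S)-2-[(E)-2-[3-acetyl-2,6-bis(methoxymethoxy)phenyl]ethenyl]-4-[2,4-bis(methoxymethoxy)phenyl]-2-methylcyclobutyl][3-bromo-2-hydroxy-4-(methoxymethoxy)phenyl]methanone (aroyl and aryl trans; styryl trans to aroyl) | C[C@@]1(/C=C/c2c(OCOC)ccc(C(C)=O)c2OCOC)C[C@H](c2ccc(OCOC)cc2OCOC)[C@H]1C(=O)c1ccc(OCOC)c(Br)c1O | intermediate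
16 | [(1R,2S,6S)-2-[3-acetyl-2,6-bis(methoxymethoxy)phenyl]-6-[2,4-bis(methoxymethoxy)phenyl]-4-methylcyclohex-3-en-1-yl][3-bromo-2-hydroxy-4-(methoxymethoxy)phenyl]methanone | CC1=C[C@H](c2c(OCOC)ccc(C(C)=O)c2OCOC)[C@H](C(=O)c2ccc(OCOC)c(Br)c2O)[C@@H](c2ccc(OCOC)cc2OCOC)C1 | intermediate
17 | 3-methylbut-1-yne | CC(C)C#C | starting material
18 | (E)-4,4,5,5-tetramethyl-2-(3-methylbut-1-en-1-yl)-1,3,2-dioxaborolane | CC(C)/C=C/B1OC(C)(C)C(C)(C)O1 | intermediate
19 | [(1R,2S,6S)-2-[3-acetyl-2,6-bis(methoxymethoxy)phenyl]-6-[2,4-bis(methoxymethoxy)phenyl]-4-methylcyclohex-3-en-1-yl][2-hydroxy-4-(methoxymethoxy)-3-[(E)-3-methylbut-1-en-1-yl]phenyl]methanone | CC1=C[C@H](c2c(OCOC)ccc(C(C)=O)c2OCOC)[C@H](C(=O)c2ccc(OCOC)c(/C=C/C(C)C)c2O)[C@@H](c2ccc(OCOC)cc2OCOC)C1 | intermediate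
20 | β-hydroxy ketone from 19 and 5 (carbinol epimers, not isolated) | CC1=C[C@H](c2c(OCOC)ccc(C(=O)CC(O)c3ccc(OCOC)cc3OCOC)c2OCOC)[C@H](C(=O)c2ccc(OCOC)c(/C=C/C(C)C)c2O)[C@@H](c2ccc(OCOC)cc2OCOC)C1 | intermediate
21 | artonin C heptakis(methoxymethyl) ether (2-OH of ring Ar2 free) | CC1=C[C@H](c2c(OCOC)ccc(C(=O)/C=C/c3ccc(OCOC)cc3OCOC)c2OCOC)[C@H](C(=O)c2ccc(OCOC)c(/C=C/C(C)C)c2O)[C@@H](c2ccc(OCOC)cc2OCOC)C1 | intermediate
22 | artonin C, (3S,4R,5S) in the ring numbering of the overview; C3/C4 cis, C4/C5 trans | CC1=C[C@H](c2c(O)ccc(C(=O)/C=C/c3ccc(O)cc3O)c2O)[C@H](C(=O)c2ccc(O)c(/C=C/C(C)C)c2O)[C@@H](c2ccc(O)cc2O)C1 | target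

**Step count**

Total: 14 steps. Longest linear sequence: 8 steps (steps 1, 2, 4, 9, 10, 12, 13, 14; the diene branch through steps 5, 6, 8 is equally long).

**Steps most likely to fail**

1. Step 10 (ring expansion). The ion pair may close at C3 with the aroyl group exo, which would give the C3/C4 trans isomer. It may also fragment into chalcone and diene and recombine, which would erode the enantiopurity set at C5. The allyl cation may be intercepted by an ortho MOM oxygen of ring Ar1 or lose a proton to a triene. Fallback: the cyclobutane is bypassed. The fallback sets out from chalcone 7 and diene 14 and joins them directly in an enantioselective, endo-selective Diels–Alder cycloaddition catalysed by a chiral borate made from B(OPh)3 and a BINOL-type diol, the diol antipode being chosen for the (5S) series. This is established chemistry for 2'-hydroxychalcones with 1-aryl-3-methylbutadienes and comes back to the route at cyclohexene 16. It makes no new compound (F0).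

2. Step 9 (photocycloaddition). The five MOM ethers and the acetyl group of the diene may sequester scandium, which would slow the sensitised pathway and lower the facial selectivity. Addition may also occur at the styrenic C2=C3 bond, and the valuable diene cannot be used in large excess. Fallback: the fallback sets out from chalcone 7 and uses isoprene in large excess under the same Ru(bpy)3(PF6)2 / Sc(OTf)3 / tBu-pybox catalysis, a simple diene of the kind for which this photocycloaddition is established. Addition at the methyl-substituted alkene should give [(1R,2S,4S)-4-[2,4-bis(methoxymethoxy)phenyl]-2-ethenyl-2-methylcyclobutyl][3-bromo-2-hydroxy-4-(methoxymethoxy)phenyl]methanone F1, any regioisomer from the other alkene being separated. Ring Ar1 is then attached by Mizoroki–Heck arylation of the vinyl group with aryl iodide 10 (Pd(OAc)2, P(o-tol)3, Et3N, DMF, 80 °C), the iodide reacting ahead of the ring Ar2 bromide, and the route is rejoined at cyclobutane 15.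

3. Step 14 (global deprotection). Prolonged protic acid may cyclise a freed ortho-phenol of ring Ar1 onto the C1=C2 alkene, isomerise the hydroxychalcone towards flavanone or flavylium species, or leave MOM groups on. Fallback: protic solvolysis is replaced by an acetal-to-silyl-ether exchange. The fallback sets out from 21, which is treated with TMSOTf and 2,2'-bipyridyl in CH2Cl2 at 0 °C, a buffered, non-protic method known for aryl MOM ethers. This should give artonin C octakis(trimethylsilyl) ether F2, which is hydrolysed with water at neutral pH to return at target 22.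

**Further compounds**

F0 | step 10 | none | none
F1 | step 9 | [(1R,2S,4S)-4-[2,4-bis(methoxymethoxy)phenyl]-2-ethenyl-2-methylcyclobutyl][3-bromo-2-hydroxy-4-(methoxymethoxy)phenyl]methanone | C[C@@]1(C=C)C[C@H](c2ccc(OCOC)cc2OCOC)[C@H]1C(=O)c1ccc(OCOC)c(Br)c1O
F2 | step 14 | artonin C octakis(trimethylsilyl) ether | CC1=C[C@H](c2c(O[Si](C)(C)C)ccc(C(=O)/C=C/c3ccc(O[Si](C)(C)C)cc3O[Si](C)(C)C)c2O[Si](C)(C)C)[C@H](C(=O)c2ccc(O[Si](C)(C)C)c(/C=C/C(C)C)c2O[Si](C)(C)C)[C@@H](c2ccc(O[Si](C)(C)C)cc2O[Si](C)(C)C)C1
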